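## Retrosynthetic overview

1. Target 15 is an all-trans oxolane (O1, C2 aryl, C3 CH2OH, C4 aroyl, C5 H2; 2S,3R,4S). The last operations are removal of two aryl silyl ethers, oxidative cleavage of a 1-arylethenyl group on C4 to the aroyl C=O, and reduction of a C3 aldehyde to the CH2OH (C9).
2. Key disconnection C2–C3: the oxolane-3-carbaldehyde is the Lewis-acid ring-contraction product of a seven-membered cyclic vinyl acetal (a 4,5-dihydro-1,3-dioxepine). Both acetal epimers converge on the all-trans product.
3. Enabling feature: C2 carries both the ring oxygen O1 and the electron-rich 4-oxygenated 3,5-dimethoxyphenyl ring, so it can be the carbon of a stabilized oxocarbenium ion. C3 carries C9, which at the aldehyde level makes C3 an enolate carbon (aldol pattern O1–C2–C3–C9=O).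
4. The dihydrodioxepine comes from an asymmetric Heck coupling of a 1-arylethenyl triflate (from acetosyringone) with the 4,7-dihydro-1,3-dioxepine acetal of syringaldehyde and (Z)-but-2-ene-1,4-diol. This sets C4 and moves the alkene into the enol-ether position.
5. Ring order: dioxepine ring (step 2), then oxolane ring (step 6); both benzene rings are bought.

Key step: step 6

Remark on naming: oxolane numbering O1, C2 (aryl), C3 (CH2OH, carbon C9), C4 (aroyl), C5 is used throughout; "ArTBS" means 4-(tert-butyldimethylsilyloxy)-3,5-dimethoxyphenyl.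

Assumption: the sense of induction in step 5 is assigned by analogy with triflate couplings of 4,7-dihydro-1,3-dioxepines; the (S)-ligand is written, and its commercial enantiomer would be used if the (5S) series formed instead.

## Route

Step 1
Reactants: 1 syringaldehyde (4-hydroxy-3,5-dimethoxybenzaldehyde)
Product: 2 4-(tert-butyldimethylsilyloxy)-3,5-dimethoxybenzaldehyde
Conditions: TBSCl, Et3N, DMAP (cat.), CH2Cl2, 0 °C to rt
Reagents that add atoms: tert-butyldimethylsilyl chloride (TBSCl), CC(C)(C)[Si](C)(C)Cl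
Why: Standard O-silylation of a phenol; the aryl silyl ether should survive mild acid, amine bases, BF3 at low temperature, NaBH4 and osmylation, and is removed last by fluoride.

Step 2
Reactants: 2 4-(tert-butyldimethylsilyloxy)-3,5-dimethoxybenzaldehyde; 3 (Z)-but-2-ene-1,4-diol
Product: 4 2-ArTBS-4,7-dihydro-1,3-dioxepine
Conditions: pyridinium p-toluenesulfonate (cat.), benzene, reflux, Dean–Stark trap
Reagents that add atoms: none
Why: Acid-catalysed acetalization driven by azeotropic removal of water; the cis diol closes the seven-membered acetal, a mirror-symmetric alkene with no stereocenter.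

Step 3
Reactants: 5 acetosyringone (1-(4-hydroxy-3,5-dimethoxyphenyl)ethan-1-one)
Product: 6 1-ArTBS-ethan-1-one
Conditions: TBSCl, Et3N, DMAP (cat.), CH2Cl2, 0 °C to rt
Reagents that add atoms: tert-butyldimethylsilyl chloride (TBSCl), CC(C)(C)[Si](C)(C)Cl
Why: Standard O-silylation of a phenol, as in step 1.

Step 4
Reactants: 6 1-ArTBS-ethan-1-one
Product: 8 1-ArTBS-ethenyl trifluoromethanesulfonate, via potassium enolate 7 (not isolated)
Conditions: KN(SiMe3)2, THF, −78 °C; then PhNTf2, −78 °C to 0 °C; rapid filtration through basic alumina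
Reagents that add atoms: N-phenylbis(trifluoromethanesulfonimide) (PhNTf2), FC(F)(F)S(=O)(=O)N(c1ccccc1)S(=O)(=O)C(F)(F)F
Why: Kinetic enolization of the methyl ketone and O-triflation of the enolate (enol triflate formation) should give the terminal alkenyl triflate.

Step 5
Reactants: 4 2-ArTBS-4,7-dihydro-1,3-dioxepine (3 equiv, excess recovered); 8 1-ArTBS-ethenyl trifluoromethanesulfonate
Product: 9 (5R)-2-ArTBS-5-(1-ArTBS-ethenyl)-4,5-dihydro-1,3-dioxepine, both C2 epimers
Conditions: Pd2(dba)3 (3 mol %), (S)-tBu-PHOX (7 mol %), iPr2NEt (3 equiv), THF, 60 °C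
Reagents that add atoms: none
Why: Asymmetric intermolecular Mizoroki–Heck reaction through a cationic alkenylpalladium complex: syn-carbopalladation is followed by syn β-hydride elimination, which can only use the C7–H (the C5–H is anti to palladium), so the alkene moves to the enol-ether position and C5 stays stereogenic. The chiral P,N ligand differentiates the enantiotopic alkene carbons and sets C5 (R); attack on either ring face gives the same C5 configuration and differs only at the acetal carbon, which step 6 erases.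

Step 6
Reactants: 9 (5R)-2-ArTBS-5-(1-ArTBS-ethenyl)-4,5-dihydro-1,3-dioxepine
Product: 11 (2S,3S,4R)-2-ArTBS-4-(1-ArTBS-ethenyl)oxolane-3-carbaldehyde, via ring-opened oxocarbenium boron enolate zwitterion 10 (not isolated)
Conditions: BF3·OEt2 (0.2 equiv), CH2Cl2, −78 °C to 0 °C; then Et3N
Reagents that add atoms: none
Why: BF3 binds the enol-ether oxygen of the cyclic vinyl acetal and heterolyses its bond to the acetal carbon, giving zwitterion 10, an aryl-stabilized oxocarbenium ion tethered to a (Z)-boron enolate; the enolate carbon then adds to the oxocarbenium carbon (intramolecular Mukaiyama aldol-type step), forming the C2–C3 bond, and release of BF3 leaves the aldehyde. The closest known reaction type is the Lewis-acid ring contraction of 4,5-dihydro-1,3-dioxepines to 2,3-disubstituted oxolane-3-carbaldehydes (a Petasis–Ferrier-type vinyl acetal rearrangement). The oxolane closes in a 5-(enolexo)-endo-trig mode with respect to the C=O+ bond, the mode through which this class of oxocarbenium ions is known to cyclize. C4 is untouched and not enolizable at this stage, so it is the fixed anchor; C3 is set trans to the C4 substituent (the enolate is attacked anti to the 1-arylethenyl group and the α-formyl centre can epimerize), and C2 is set trans to C3 under thermodynamic control, because the closure is reversible on warming and the all-trans isomer carries all three substituents pseudo-equatorial. Since the acetal carbon becomes planar in 10, both C2 epimers of 9 should converge on the one product. The step needs chemoselectivity for the enolate carbon over the 1-arylethenyl π bond, which the far higher nucleophilicity of the enolate, its generation inside the ion pair and the five- versus six-membered closure should secure.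

Step 7
Reactants: 11 (2S,3S,4R)-2-ArTBS-4-(1-ArTBS-ethenyl)oxolane-3-carbaldehyde
Product: 12 [(2S,3R,4R)-2-ArTBS-4-(1-ArTBS-ethenyl)oxolan-3-yl]methanol
Conditions: NaBH4, MeOH/CH2Cl2, −20 °C
Reagents that add atoms: none
Why: Borohydride reduction of the aldehyde; this fixes C3, which is no longer epimerizable once the formyl group is gone.

Step 8
Reactants: 12 [(2S,3R,4R)-2-ArTBS-4-(1-ArTBS-ethenyl)oxolan-3-yl]methanol
Product: 14 ArTBS [(2S,3R,4S)-2-ArTBS-3-(hydroxymethyl)oxolan-4-yl] ketone, via diol 13 (not isolated)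
Conditions: OsO4 (2 mol %), NaIO4 (4 equiv), 2,6-lutidine, dioxane/H2O (3:1), rt
Reagents that add atoms: osmium tetroxide (OsO4, transfers the oxygen), O=[Os](=O)(=O)=O; sodium periodate (NaIO4, terminal oxidant that regenerates OsO4), [Na+].[O-]I(=O)(=O)=O
Why: Lemieux–Johnson oxidation: dihydroxylation of the 1,1-disubstituted alkene and periodate cleavage of the diol unveil the aryl ketone. The trans C3/C4 arrangement prevents hemiketal formation with the CH2OH, and the C4 configuration is the thermodynamically preferred one should it enolize.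

Step 9
Reactants: 14 ArTBS [(2S,3R,4S)-2-ArTBS-3-(hydroxymethyl)oxolan-4-yl] ketone
Product: 15 (4-hydroxy-3,5-dimethoxyphenyl) [(2S,3R,4S)-2-(4-hydroxy-3,5-dimethoxyphenyl)-3-(hydroxymethyl)oxolan-4-yl] ketone (target)
Conditions: Bu4NF (2.4 equiv), AcOH (2.6 equiv), THF, 0 °C
Reagents that add atoms: none
Why: Fluoride cleavage of both aryl silyl ethers; the acetic acid buffer keeps phenoxide and ketone enolate concentrations low, so β-elimination of O1 and quinone-methide opening at C2 should not compete.

## Compound list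

1 | syringaldehyde | COc1cc(C=O)cc(OC)c1O | starting material
2 | 4-(tert-butyldimethylsilyloxy)-3,5-dimethoxybenzaldehyde | COc1cc(C=O)cc(OC)c1O[Si](C)(C)C(C)(C)C | intermediate
3 | (Z)-but-2-ene-1,4-diol | OC/C=C\CO | starting material
4 | 2-ArTBS-4,7-dihydro-1,3-dioxepine | COc1cc(C2OCC=CCO2)cc(OC)c1O[Si](C)(C)C(C)(C)C | intermediate
5 | acetosyringone | CC(=O)c1cc(OC)c(O)c(OC)c1 | starting material
6 | 1-ArTBS-ethan-1-one | CC(=O)c1cc(OC)c(O[Si](C)(C)C(C)(C)C)c(OC)c1 | intermediate
7 | potassium enolate of 6 (formed in the flask) | [K+].[O-]C(=C)c1cc(OC)c(O[Si](C)(C)C(C)(C)C)c(OC)c1 | intermediate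
8 | 1-ArTBS-ethenyl trifluoromethanesulfonate | C=C(OS(=O)(=O)C(F)(F)F)c1cc(OC)c(O[Si](C)(C)C(C)(C)C)c(OC)c1 | intermediate
9 | (5R)-2-ArTBS-5-(1-ArTBS-ethenyl)-4,5-dihydro-1,3-dioxepine, both C2 epimers | COc1cc(C(=C)[C@@H]2COC(c3cc(OC)c(O[Si](C)(C)C(C)(C)C)c(OC)c3)OC=C2)cc(OC)c1O[Si](C)(C)C(C)(C)C | intermediate
10 | ring-opened zwitterion: ArTBS-oxocarbenium ion tethered to the (Z)-trifluoroborate enolate (formed in the flask) | COc1cc(C(=C)[C@@H](/C=C\O[B-](F)(F)F)C[O+]=Cc2cc(OC)c(O[Si](C)(C)C(C)(C)C)c(OC)c2)cc(OC)c1O[Si](C)(C)C(C)(C)C | intermediate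
11 | (2S,3S,4R)-2-ArTBS-4-(1-ArTBS-ethenyl)oxolane-3-carbaldehyde | COc1cc(C(=C)[C@@H]2CO[C@H](c3cc(OC)c(O[Si](C)(C)C(C)(C)C)c(OC)c3)[C@H]2C=O)cc(OC)c1O[Si](C)(C)C(C)(C)C | intermediate
12 | [(2S,3R,4R)-2-ArTBS-4-(1-ArTBS-ethenyl)oxolan-3-yl]methanol | COc1cc(C(=C)[C@@H]2CO[C@H](c3cc(OC)c(O[Si](C)(C)C(C)(C)C)c(OC)c3)[C@H]2CO)cc(OC)c1O[Si](C)(C)C(C)(C)C | intermediate
13 | 1-ArTBS-1-[(2S,3R,4S)-2-ArTBS-3-(hydroxymethyl)oxolan-4-yl]ethane-1,2-diol, both carbinol epimers (formed in the flask) | COc1cc(C(O)(CO)[C@@H]2CO[C@H](c3cc(OC)c(O[Si](C)(C)C(C)(C)C)c(OC)c3)[C@H]2CO)cc(OC)c1O[Si](C)(C)C(C)(C)C | intermediate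
14 | ArTBS [(2S,3R,4S)-2-ArTBS-3-(hydroxymethyl)oxolan-4-yl] ketone | COc1cc(C(=O)[C@@H]2CO[C@H](c3cc(OC)c(O[Si](C)(C)C(C)(C)C)c(OC)c3)[C@H]2CO)cc(OC)c1O[Si](C)(C)C(C)(C)C | intermediate
15 | (4-hydroxy-3,5-dimethoxyphenyl) [(2S,3R,4S)-2-(4-hydroxy-3,5-dimethoxyphenyl)-3-(hydroxymethyl)oxolan-4-yl] ketone | COc1cc(C(=O)[C@@H]2CO[C@H](c3cc(OC)c(O)c(OC)c3)[C@H]2CO)cc(OC)c1O | target

## Step count and risks

Total steps: 9. Longest linear sequence: 7 (steps 1, 2, 5, 6, 7, 8, 9; the branch through steps 3 and 4 is equally long).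

Three steps most likely to fail:

**Step 6.** The 1-arylethenyl π bond may intercept the oxocarbenium ion (six-membered Prins closure or cationic oligomerization), or equilibration may stop at the kinetic 2,3-cis stage. The fallback sets out from 9 and returns at 14. The ring contraction would be run under Petasis–Ferrier conditions with Al(iBu)3 in CH2Cl2 at −78 °C, where the aluminium-templated rearrangement is followed at once by hydride transfer from an isobutyl group to the aluminium-bound aldehyde. No free oxocarbenium ion is then warmed in the presence of the styrene, and the product is the alcohol directly, expected as the kinetic C2 epimer, the 2,3-cis alcohol F1. The conditions of step 8 would take F1 through the diol F2 to the 2,3-cis ketone F3, which no longer contains an alkene. F3 would then be equilibrated at C2 with camphorsulfonic acid (or catalytic BF3·OEt2) in CH2Cl2, by ionization of the benzylic C2–O1 bond to the aryl-stabilized cation and re-closure, to give 14.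

**Step 5.** Enantiofacial discrimination at the alkene may be poor. The fallback sets out from 4 and 8 and returns at 12. The coupling would be run with an achiral catalyst (Pd(OAc)2, 1,3-bis(diphenylphosphino)propane, iPr2NEt, THF), which gives 9 together with its (5S) counterpart F4. Steps 6 and 7 applied to this mixture would take F4 through the enantiomeric zwitterion F5 and the enantiomeric aldehyde F6 to the enantiomeric alcohol F7 alongside 12. Alcohol 12 would be separated from F7 by preparative chromatography on a chiral stationary phase, so that the absolute configuration comes from resolution and not from the catalyst.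

**Step 4.** The electron-rich alkenyl triflate may lose triflate by ionization during isolation. The fallback sets out from 6 and returns at 9. Ketone 6 would be converted with P(OPh)3, Br2 and Et3N in CH2Cl2 (−60 °C to rt) into the bench-stable 1-ArTBS-1-bromoethene F8. F8 would be coupled with 4 under the catalyst of step 5 with Ag3PO4 as halide scavenger, which restores the cationic alkenylpalladium pathway and should give 9.

Further compounds
F1 | step 6 | [(2R,3R,4R)-2-ArTBS-4-(1-ArTBS-ethenyl)oxolan-3-yl]methanol (2,3-cis alcohol) | COc1cc(C(=C)[C@@H]2CO[C@@H](c3cc(OC)c(O[Si](C)(C)C(C)(C)C)c(OC)c3)[C@H]2CO)cc(OC)c1O[Si](C)(C)C(C)(C)C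
F2 | step 6 | 1-ArTBS-1-[(2R,3R,4S)-2-ArTBS-3-(hydroxymethyl)oxolan-4-yl]ethane-1,2-diol, both carbinol epimers | COc1cc(C(O)(CO)[C@@H]2CO[C@@H](c3cc(OC)c(O[Si](C)(C)C(C)(C)C)c(OC)c3)[C@H]2CO)cc(OC)c1O[Si](C)(C)C(C)(C)C
F3 | step 6 | ArTBS [(2R,3R,4S)-2-ArTBS-3-(hydroxymethyl)oxolan-4-yl] ketone (2,3-cis ketone) | COc1cc(C(=O)[C@@H]2CO[C@@H](c3cc(OC)c(O[Si](C)(C)C(C)(C)C)c(OC)c3)[C@H]2CO)cc(OC)c1O[Si](C)(C)C(C)(C)C
F4 | step 5 | (5S)-2-ArTBS-5-(1-ArTBS-ethenyl)-4,5-dihydro-1,3-dioxepine, both C2 epimers | COc1cc(C(=C)[C@H]2COC(c3cc(OC)c(O[Si](C)(C)C(C)(C)C)c(OC)c3)OC=C2)cc(OC)c1O[Si](C)(C)C(C)(C)C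
F5 | step 5 | enantiomer of zwitterion 10 | COc1cc(C(=C)[C@H](/C=C\O[B-](F)(F)F)C[O+]=Cc2cc(OC)c(O[Si](C)(C)C(C)(C)C)c(OC)c2)cc(OC)c1O[Si](C)(C)C(C)(C)C
F6 | step 5 | (2R,3R,4S)-2-ArTBS-4-(1-ArTBS-ethenyl)oxolane-3-carbaldehyde (enantiomer of 11) | COc1cc(C(=C)[C@H]2CO[C@@H](c3cc(OC)c(O[Si](C)(C)C(C)(C)C)c(OC)c3)[C@@H]2C=O)cc(OC)c1O[Si](C)(C)C(C)(C)C
F7 | step 5 | [(2R,3S,4S)-2-ArTBS-4-(1-ArTBS-ethenyl)oxolan-3-yl]methanol (enantiomer of 12) | COc1cc(C(=C)[C@H]2CO[C@@H](c3cc(OC)c(O[Si](C)(C)C(C)(C)C)c(OC)c3)[C@@H]2CO)cc(OC)c1O[Si](C)(C)C(C)(C)C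
F8 | step 4 | 1-ArTBS-1-bromoethene | C=C(Br)c1cc(OC)c(O[Si](C)(C)C(C)(C)C)c(OC)c1
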